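**Retrosynthetic overview**
- The furan ring is the only ring built and it is closed last, at O1–C2, by 5-endo-dig attack of a ring A phenoxide on a diarylalkyne.
- The diarylalkyne comes from 4-iodoresorcinol (ring A) and a ring B arylacetylene, which is the one-carbon homologue of 3,5-dihydroxy-2,6-diprenylbenzaldehyde; homologation, coupling and O-cyclisation are run as one operation.
- Both prenyl groups trace back to two aryl–O–C(CH3)2–CH=CH2 ethers, made by C–O bond formation (zerovalent-palladium allylic etherification) and moved to carbon by a double aromatic Claisen shift that the formyl group steers to its two ortho carbons.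
- Rings A and B are bought as benzenoid units (4-iodoresorcinol, 3,5-dihydroxybenzaldehyde); no protecting groups are used.

Assumption: the target has no stereocentre and no stereogenic double bond, so it is one achiral compound and no stereocontrol is needed; compounds 2 and 6 are taken as catalogue items.

**Step 1**
Reactants: 1 3,5-dihydroxybenzaldehyde; 2 tert-butyl (2-methylbut-3-en-2-yl) carbonate
Product: 3 3,5-bis[(2-methylbut-3-en-2-yl)oxy]benzaldehyde
Conditions: 2 (2.6 equiv), Pd(PPh3)4 (5 mol %), THF, 0 °C to 23 °C, Ar
Reagents that add atoms: none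
Why: Tsuji–Trost allylic etherification, in which zerovalent palladium ionises the tertiary carbonate with loss of CO2, the tert-butoxide formed deprotonates the phenol, and the phenoxide attacks the more substituted allyl terminus under kinetic control at low temperature to give the tertiary ether; the aldehyde is untouched and no stereocentre is formed.

**Step 2**
Reactants: 3 3,5-bis[(2-methylbut-3-en-2-yl)oxy]benzaldehyde
Product: 5 3,5-dihydroxy-2,6-bis(3-methylbut-2-en-1-yl)benzaldehyde, via mono-rearranged phenol 4 (not isolated)
Conditions: xylenes (base-washed glass), 130 °C, Ar, 6–10 h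
Reagents that add atoms: none
Why: Double aromatic Claisen rearrangement, in which each [3,3] shift inverts the allyl unit so the CH2 terminus bonds to the ring and a linear prenyl group results after re-aromatisation; the meta formyl group (acceptor) directs migration to the carbon next to it and the meta oxygen (donor) directs para to itself, so both point to C2 and C6, while C4 is flanked by two oxygens; no stereocentre is formed.

**Step 3**
Reactants: 5 3,5-dihydroxy-2,6-bis(3-methylbut-2-en-1-yl)benzaldehyde; 6 4-iodobenzene-1,3-diol
Product: 9 Mulberrofuran V, via terminal alkyne 7 (not isolated), via ortho-alkynylphenol 8 (not isolated)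
Conditions: dimethyl (1-diazo-2-oxopropyl)phosphonate (1.2 equiv), Cs2CO3 (6 equiv), MeOH/DMF 1:4, 23 °C, 8 h; then 6 (1.3 equiv), CuI (10 mol %), 1,10-phenanthroline (20 mol %), degassed, 100 °C, 12 h; NH4Cl work-up
Reagents that add atoms: dimethyl (1-diazo-2-oxopropyl)phosphonate, COP(=O)(OC)C(=[N+]=[N-])C(C)=O
Why: Proposed new method: a copper-only three-component homologative heteroannulation in which methoxide cleaves the acetyl group of the reagent, the diazomethylphosphonate anion adds to the hindered aldehyde and collapses (Horner–Wadsworth–Emmons-type elimination, loss of N2, 1,2-hydrogen shift) to alkyne 7, the same carbonate base and CuI turn 7 into a monovalent copper acetylide that couples with the ortho-iodophenoxide of 6 through a trivalent copper intermediate to give 8, and the ortho phenoxide of ring A then adds 5-endo-dig to the copper-activated alkyne to form the O1–C2 bond (the ring B hydroxyls are meta to the alkyne and cannot cyclise); the closest known reaction types are the Seyferth–Gilbert/Ohira–Bestmann homologation and the copper-catalysed Castro–Stephens coupling–cyclisation of 2-iodophenols with arylacetylenes, which to my knowledge have not been merged into one operation or run on an unprotected, di-ortho-substituted polyphenolic aldehyde; no stereocentre is formed.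

**Compound list**
1 | 3,5-dihydroxybenzaldehyde | O=Cc1cc(O)cc(O)c1 | starting material
2 | tert-butyl (2-methylbut-3-en-2-yl) carbonate | C=CC(C)(C)OC(=O)OC(C)(C)C | starting material
3 | 3,5-bis[(2-methylbut-3-en-2-yl)oxy]benzaldehyde | O=Cc1cc(OC(C)(C)C=C)cc(OC(C)(C)C=C)c1 | intermediate
4 | 3-hydroxy-2-(3-methylbut-2-en-1-yl)-5-[(2-methylbut-3-en-2-yl)oxy]benzaldehyde | O=Cc1cc(OC(C)(C)C=C)cc(O)c1CC=C(C)C | intermediate
5 | 3,5-dihydroxy-2,6-bis(3-methylbut-2-en-1-yl)benzaldehyde | O=Cc1c(CC=C(C)C)c(O)cc(O)c1CC=C(C)C | intermediate
6 | 4-iodobenzene-1,3-diol (4-iodoresorcinol) | Oc1ccc(I)c(O)c1 | starting material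
7 | 5-ethynyl-4,6-bis(3-methylbut-2-en-1-yl)benzene-1,3-diol | C#Cc1c(CC=C(C)C)c(O)cc(O)c1CC=C(C)C | intermediate
8 | 4-{[3,5-dihydroxy-2,6-bis(3-methylbut-2-en-1-yl)phenyl]ethynyl}benzene-1,3-diol | Oc1ccc(C#Cc2c(CC=C(C)C)c(O)cc(O)c2CC=C(C)C)c(O)c1 | intermediate
9 | Mulberrofuran V, 5-(6-hydroxy-1-benzofuran-2-yl)-4,6-bis(3-methylbut-2-en-1-yl)benzene-1,3-diol | CC(C)=CCc1c(O)cc(O)c(CC=C(C)C)c1-c1cc2ccc(O)cc2o1 | target

**Totals**
Total step count: 3. Longest linear sequence: 3 (1 → 3 → 5 → 9).

**Steps most likely to fail**

Step 3 (the proposed new step) is the most exposed. Leftover diazo reagent can be decomposed by copper, the free phenoxides can undergo Ullmann-type O-arylation at 100 °C, the alkyne can dimerise oxidatively if air enters, and the di-ortho-substituted aldehyde may homologate slowly. The fallback uses known chemistry, sets out from 5 and 6 and comes back at 9. Aldehyde 5 is homologated under standard Ohira–Bestmann conditions (K2CO3, MeOH, 23 °C) and alkyne 7 is isolated. Separately, 6 is acetylated (Ac2O, pyridine) to 4-iodo-1,3-phenylene diacetate F5. Sonogashira coupling of 7 with F5 (Pd(PPh3)2Cl2, CuI, Et3N, THF, 40 °C) gives 4-{[3,5-dihydroxy-2,6-bis(3-methylbut-2-en-1-yl)phenyl]ethynyl}-1,3-phenylene diacetate F6. K2CO3 in MeOH at 60 °C then removes both acetates (and any acetyl that has migrated), and the freed ortho phenoxide closes 5-endo-dig to 9.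

Step 2 can fail through partial migration to C4 (between the two oxygens), through loss of isoprene from the tertiary ethers, or through acid-triggered chroman formation from the ortho-prenylphenols. The fallback fixes the positions by halogenation and cross-coupling; it sets out from 1 and comes back at 5. Compound 1 is protected (MOMCl, i-Pr2NEt, CH2Cl2) as 3,5-bis(methoxymethoxy)benzaldehyde F2. NBS (2.1 equiv, MeCN) brominates para to each ether oxygen to give 2,6-dibromo-3,5-bis(methoxymethoxy)benzaldehyde F3. Double Stille coupling with tributyl(3-methylbut-2-en-1-yl)stannane (Pd(PPh3)4, DMF, 90 °C) gives 3,5-bis(methoxymethoxy)-2,6-bis(3-methylbut-2-en-1-yl)benzaldehyde F4. Catalytic HCl in MeOH at 25 °C releases 5.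

Step 1 can fail if the palladium re-ionises the aryl ether (the formyl-bearing phenoxide is a fair leaving group), which leads to the linear prenyl ether or C-allylation, or if etherification stops at the mono-ether. The fallback avoids allyl-palladium chemistry; it sets out from 1 and comes back at 3. Compound 1 is alkylated with 3-chloro-3-methylbut-1-yne (K2CO3, KI, CuI cat., acetone, 55 °C) to 3,5-bis[(2-methylbut-3-yn-2-yl)oxy]benzaldehyde F1. Semi-hydrogenation (H2, Pd/CaCO3 poisoned with Pb(OAc)2, quinoline, EtOAc, 23 °C) gives 3.

**Further compounds**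
F1 | step 1 | 3,5-bis[(2-methylbut-3-yn-2-yl)oxy]benzaldehyde | O=Cc1cc(OC(C)(C)C#C)cc(OC(C)(C)C#C)c1
F2 | step 2 | 3,5-bis(methoxymethoxy)benzaldehyde | O=Cc1cc(OCOC)cc(OCOC)c1
F3 | step 2 | 2,6-dibromo-3,5-bis(methoxymethoxy)benzaldehyde | O=Cc1c(Br)c(OCOC)cc(OCOC)c1Br
F4 | step 2 | 3,5-bis(methoxymethoxy)-2,6-bis(3-methylbut-2-en-1-yl)benzaldehyde | O=Cc1c(CC=C(C)C)c(OCOC)cc(OCOC)c1CC=C(C)C
F5 | step 3 | 4-iodo-1,3-phenylene diacetate | CC(=O)Oc1ccc(I)c(OC(C)=O)c1
F6 | step 3 | 4-{[3,5-dihydroxy-2,6-bis(3-methylbut-2-en-1-yl)phenyl]ethynyl}-1,3-phenylene diacetate | CC(=O)Oc1ccc(C#Cc2c(CC=C(C)C)c(O)cc(O)c2CC=C(C)C)c(OC(C)=O)c1
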